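The runs are calculated from invented constants.

If you want a number for red and violet today, I would not start from a rate constant. I would start from the D share: D over D plus E at one moment, the part of the converted J that has reached D.

all flasks: J 1.5 M

| run | X | remark | time |
|---|---|---|---|
| west | 1.1 M | run made earlier |  |
| east | 1.7 M | run made earlier |  |
| red | 2.25 M |  | 10 d |
| violet | 2.25 M |  | 15 d |

| run | time / d | D / % | E / % | J / % |
|---|---|---|---|---|
| west | 0.625 | 0.6 | 10.7 | 87.8 |
| west | 1.04 | 2.7 | 16.1 | 81.8 |
| west | 1.67 | 7.3 | 21.0 | 73.5 |
| west | 3.00 | 12.5 | 24.9 | 64.7 |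
| west | 5.00 | 18.0 | 24.1 | 55.6 |
| west | 8.00 | 28.7 | 21.8 | 49.0 |
| east | 1.25 | 5.0 | 23.9 | 69.2 |
| east | 2.50 | 11.3 | 31.4 | 53.0 |
| east | 4.00 | 21.4 | 32.2 | 45.4 |
| east | 5.00 | 27.8 | 31.6 | 41.9 |
| east | 6.00 | 30.9 | 29.9 | 38.6 |
| east | 8.00 | 37.8 | 27.9 | 34.8 |

(readings scatter by 1 percentage point)

1. which of these there is most of at the end, counted by the J in it, red (D / J / E)
2. which of these there is most of at the end, counted by the J in it, violet (D / J / E)
3. how much there is at the end of the one of these that leads, in percent of the J charged: red
4. how much there is at the end of the one of these that leads, in percent of the J charged: violet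

At 8.00 d the share reads 56.8% in west and 57.5% in east, about the same although the X charges differ. So I let the share follow the clock. Averaged over both runs it reads 44.8% at 5.00 d and 57.2% at 8.00 d, a gain of 12 percentage points.

That mean rise per day is half of what east showed from 2.50 d to 5.00 d. So I let each further stretch of 3.00 d gain half the one before. That puts the D share at 61.3% for 10 d and at 67.0% for 15 d. A mean slope stands in for a curve here, so hold these loosely.

Your forecast leaves 19% and 13% of J. Taking roughly 80.0% and 87.5% as converted, I get D at 49.1% in red and 58.6% in violet. The forecast also has D leading in red and D in violet, but higher, at 58% and 73%. One of its grounds is that “E → D is first order and does not use X”. Mine is lower.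

The flasks give D in the lead, 49.0% in red and 55.7% in violet.

    J + X → E + Q (k = 0.00930 L mol⁻¹ h⁻¹)
    E ⇌ D (K = 2.30, k = 0.0100 h⁻¹)
    2 X → G (k = 0.00240 L mol⁻¹ h⁻¹)

Red's D share is 62.1% against my 61.3%, and violet's is 66.8% against 67.0%. The forecast parts from the flask at E: red holds 29.9%, where the forecast had 23. Now take a neighbouring flask, red with X cut to 0.56 M. Its J left at 10.0 d is 68.6%, so 61.3% of the remainder gives D at 19.2%. That neighbour holds D at 19.2% and E at 12.2%, a share of 61.1%. The lead there goes to J, at 68.6%.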